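**Retrosynthetic overview**
1. The butenolide is the last ring formed: ring-closing metathesis of acrylate 28, made from the 2-substituted allylic alcohol 27.
2. 27 is cut at the C(sp3)–C(sp2) bond next to the ring-side trisubstituted olefin: B-alkyl Suzuki coupling of ring fragment 12 (as its 9-BBN adduct) with (E)-vinyl iodide 25.
3. The cyclohexene ring is formed first: organocatalytic Michael addition of ethyl acetoacetate to crotonaldehyde followed by intramolecular aldol condensation gives 5 (sets the secondary methyl centre); anti C-methylation then sets the quaternary centre.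
4. Chain fragment 25 comes from acetoacetate dianion alkylation, enol phosphate/cuprate coupling (first E-olefin), hydrozirconation–iodination (second E-olefin) and methallyl alcohol dianion alkylation.

Assumption: 5 is drawn as its trans C1 epimer; C1 is epimerisable and is reset in step 2, so its configuration there does not matter.

**Ring fragment**

Step 1
Reactants: 1 ethyl acetoacetate; 2 (E)-but-2-enal (crotonaldehyde)
Product: 5 ethyl (1S,6R)-6-methyl-2-oxocyclohex-3-ene-1-carboxylate, via Michael adduct 3 (not isolated), via aldol adduct 4 (not isolated)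
Conditions: (S)-2-[bis(3,5-bis(trifluoromethyl)phenyl)(trimethylsilyloxy)methyl]pyrrolidine (10 mol %), toluene, rt; then p-TsOH·H2O (20 mol %), 80 °C
Reagents that add atoms: none
Why: Iminium-ion organocatalytic Michael addition delivers the keto ester to the β-carbon of the (E)-iminium ion from the face opposite the bulky diarylsilyloxymethyl group, setting the methyl-bearing centre as R (about 90–95% ee expected), and acid then closes the six-membered ring by intramolecular aldol condensation of the methyl ketone onto the aldehyde, the only enol/carbonyl pairing that gives an unstrained ring.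

Step 2
Reactants: 5 ethyl (1S,6R)-6-methyl-2-oxocyclohex-3-ene-1-carboxylate
Product: 6 ethyl (1R,6R)-1,6-dimethyl-2-oxocyclohex-3-ene-1-carboxylate
Conditions: K2CO3, MeI, acetone, rt
Reagents that add atoms: iodomethane, CI
Why: C-alkylation of the β-keto ester enolate, in which the C6 methyl sits pseudoaxial to avoid allylic strain with the planar ester so that MeI enters anti to it, giving the quaternary centre with the two methyls trans and the ester cis to the C6 methyl (minor epimer removed by chromatography).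

Step 3
Reactants: 6 ethyl (1R,6R)-1,6-dimethyl-2-oxocyclohex-3-ene-1-carboxylate
Product: 8 ethyl (1R,6R)-1,6-dimethyl-2-{[(trifluoromethyl)sulfonyl]oxy}cyclohex-2-ene-1-carboxylate, via lithium enolate 7 (not isolated)
Conditions: LiBH(s-Bu)3, THF, −78 °C; then PhNTf2, −78 °C to rt
Reagents that add atoms: N-phenylbis(trifluoromethanesulfonimide), O=S(=O)(N(c1ccccc1)S(=O)(=O)C(F)(F)F)C(F)(F)F
Why: Conjugate hydride reduction of the β-unsubstituted, carbonyl-hindered cyclohexenone generates the enolate regiospecifically, and O-triflation traps it as the C2=C3 enol triflate without touching either stereocentre.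

Step 4
Reactants: 8 ethyl (1R,6R)-1,6-dimethyl-2-{[(trifluoromethyl)sulfonyl]oxy}cyclohex-2-ene-1-carboxylate
Product: 9 ethyl (1R,6R)-1,2,6-trimethylcyclohex-2-ene-1-carboxylate
Conditions: MeMgBr, Fe(acac)3 (5 mol %), THF/NMP, −30 to 0 °C
Reagents that add atoms: methylmagnesium bromide, C[Mg]Br
Why: Iron-catalysed Kumada-type cross-coupling of the alkenyl triflate is far faster than Grignard attack on the hindered α-quaternary ester and installs the vinylic methyl with the double bond fixed at C2=C3.

Step 5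
Reactants: 9 ethyl (1R,6R)-1,2,6-trimethylcyclohex-2-ene-1-carboxylate
Product: 10 [(1R,6R)-1,2,6-trimethylcyclohex-2-en-1-yl]methanol
Conditions: LiAlH4, Et2O, 0 °C to rt
Reagents that add atoms: none
Why: Hydride reduction of the ester to the neopentyl primary alcohol, with the isolated trisubstituted olefin inert.

Step 6
Reactants: 10 [(1R,6R)-1,2,6-trimethylcyclohex-2-en-1-yl]methanol
Product: 11 (1R,6R)-1,2,6-trimethylcyclohex-2-ene-1-carbaldehyde
Conditions: Dess–Martin periodinane, CH2Cl2, rt
Reagents that add atoms: none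
Why: Dess–Martin oxidation stops cleanly at the aldehyde, which has no α-hydrogen and so cannot epimerise.

Step 7
Reactants: 11 (1R,6R)-1,2,6-trimethylcyclohex-2-ene-1-carbaldehyde
Product: 12 (5R,6R)-6-ethenyl-1,5,6-trimethylcyclohex-1-ene
Conditions: Ph3PCH3Br, KOt-Bu, THF, 0 °C to rt
Reagents that add atoms: methyltriphenylphosphonium bromide, C[P+](c1ccccc1)(c1ccccc1)c1ccccc1.[Br-]
Why: Wittig methylenation with the small unstabilised ylide works on hindered, non-enolisable aldehydes and gives the vinyl handle (product is volatile and is carried on as a pentane/THF solution).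

**Chain fragment**

Step 8
Reactants: 1 ethyl acetoacetate; 13 1-bromobut-2-yne
Product: 15 ethyl 3-oxooct-6-ynoate, via acetoacetate dianion 14 (not isolated)
Conditions: NaH, THF, 0 °C; n-BuLi, 0 °C; then 13, 0 °C to rt
Reagents that add atoms: none
Why: Weiler dianion alkylation, in which the more basic γ-carbanion of the 1,3-dianion reacts selectively with the primary propargylic bromide.

Step 9
Reactants: 15 ethyl 3-oxooct-6-ynoate
Product: 17 ethyl (2Z)-3-[(diethoxyphosphoryl)oxy]oct-2-en-6-ynoate, via sodium enolate 16 (not isolated)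
Conditions: NaH, Et2O, 0 °C; then ClP(O)(OEt)2, 0 °C to rt
Reagents that add atoms: diethyl chlorophosphate, CCOP(=O)(Cl)OCC
Why: The sodium-chelated (Z)-enolate formed in ether is O-phosphorylated with retention, giving the (Z)-enol phosphate stereoselectively.

Step 10
Reactants: 17 ethyl (2Z)-3-[(diethoxyphosphoryl)oxy]oct-2-en-6-ynoate
Product: 18 ethyl (2E)-3-methyloct-2-en-6-ynoate
Conditions: Me2CuLi (from MeLi, CuI), Et2O, −78 to −45 °C
Reagents that add atoms: lithium dimethylcuprate, [Li+].C[Cu-]C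
Why: Cuprate addition–elimination on the β-phosphoryloxy enoate proceeds with retention, so methyl ends cis to the ester and the (E)-trisubstituted olefin is formed stereospecifically, while the unactivated alkyne is inert.

Step 11
Reactants: 18 ethyl (2E)-3-methyloct-2-en-6-ynoate
Product: 19 (2E)-3-methyloct-2-en-6-yn-1-ol
Conditions: i-Bu2AlH, CH2Cl2, −78 °C
Reagents that add atoms: none
Why: 1,2-Reduction of the enoate by the aluminium hydride gives the allylic alcohol without changing olefin geometry.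

Step 12
Reactants: 19 (2E)-3-methyloct-2-en-6-yn-1-ol
Product: 21 (2E,6E)-7-iodo-3-methylocta-2,6-dien-1-ol, via vinylzirconocene 20 (not isolated)
Conditions: Cp2Zr(H)Cl (3 equiv), THF, 50 °C; then I2, 0 °C
Reagents that add atoms: iodine, [I][I]
Why: Syn-hydrozirconation of the methyl alkyne (one equivalent of reagent is consumed by the hydroxyl), equilibrated by excess reagent to place zirconium on the less hindered methyl-bearing carbon (about 10:1 or better expected), followed by iodinolysis with retention, gives the (E)-2-iodoalkene.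

Step 13
Reactants: 21 (2E,6E)-7-iodo-3-methylocta-2,6-dien-1-ol
Product: 22 (2E,6E)-1-bromo-7-iodo-3-methylocta-2,6-diene
Conditions: CBr4, PPh3, CH2Cl2, 0 °C
Reagents that add atoms: carbon tetrabromide, BrC(Br)(Br)Br
Why: Appel bromination converts the primary allylic alcohol to the bromide under neutral conditions without allylic transposition or loss of geometry.

Step 14
Reactants: 22 (2E,6E)-1-bromo-7-iodo-3-methylocta-2,6-diene; 23 2-methylprop-2-en-1-ol (methallyl alcohol)
Product: 25 (5E,9E)-10-iodo-6-methyl-2-methylideneundeca-5,9-dien-1-ol, via methallyl dianion 24 (not isolated)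
Conditions: 23, n-BuLi (2 equiv), TMEDA, Et2O, 0 °C to rt; then 22, THF, −78 to 0 °C
Reagents that add atoms: none
Why: The allylic carbanion of the alkoxide dianion C-alkylates the primary allylic bromide by direct SN2 displacement at low temperature (no free n-BuLi left), giving the 2-substituted allylic alcohol.

**Coupling and endgame**

Step 15
Reactants: 12 (5R,6R)-6-ethenyl-1,5,6-trimethylcyclohex-1-ene; 25 (5E,9E)-10-iodo-6-methyl-2-methylideneundeca-5,9-dien-1-ol
Product: 27 (5E,9E)-6,10-dimethyl-2-methylidene-12-[(1R,6R)-1,2,6-trimethylcyclohex-2-en-1-yl]dodeca-5,9-dien-1-ol, via alkylborane 26 (not isolated)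
Conditions: 12, 9-BBN, THF, rt; then 25, Pd(dppf)Cl2 (5 mol %), AsPh3, Cs2CO3, DMF/H2O, rt
Reagents that add atoms: none
Why: 9-BBN hydroborates only the monosubstituted vinyl group (anti-Markovnikov), and B-alkyl Suzuki–Miyaura coupling with the vinyl iodide proceeds with retention, giving the (E)-trisubstituted olefin while tolerating the free hydroxyl.

Step 16
Reactants: 27 (5E,9E)-6,10-dimethyl-2-methylidene-12-[(1R,6R)-1,2,6-trimethylcyclohex-2-en-1-yl]dodeca-5,9-dien-1-ol
Product: 28 (5E,9E)-6,10-dimethyl-2-methylidene-12-[(1R,6R)-1,2,6-trimethylcyclohex-2-en-1-yl]dodeca-5,9-dien-1-yl prop-2-enoate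
Conditions: acryloyl chloride, Et3N, CH2Cl2, 0 °C
Reagents that add atoms: acryloyl chloride, C=CC(=O)Cl
Why: Simple O-acylation of the unhindered primary allylic alcohol.

Step 17
Reactants: 28 (5E,9E)-6,10-dimethyl-2-methylidene-12-[(1R,6R)-1,2,6-trimethylcyclohex-2-en-1-yl]dodeca-5,9-dien-1-yl prop-2-enoate
Product: 29 4-{(3E,7E)-4,8-dimethyl-10-[(1R,6R)-1,2,6-trimethylcyclohex-2-en-1-yl]deca-3,7-dien-1-yl}furan-2(5H)-one
Conditions: second-generation Grubbs catalyst (H2IMes)(PCy3)Cl2Ru=CHPh (10 mol %), CH2Cl2 (2 mM), 40 °C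
Reagents that add atoms: none
Why: Ring-closing metathesis between the acrylate and the 1,1-disubstituted olefin closes the five-membered butenolide with loss of ethene, while the three trisubstituted olefins are unreactive and no other ring size is accessible.

**Compound list**
1 | ethyl acetoacetate (ethyl 3-oxobutanoate) | CCOC(=O)CC(C)=O | starting material
2 | (E)-but-2-enal (crotonaldehyde) | C/C=C/C=O | starting material
3 | ethyl (3R)-2-acetyl-3-methyl-5-oxopentanoate (Michael adduct, C2 epimers, in equilibrium with its cyclic hemiacetal) | CCOC(=O)C(C(C)=O)[C@H](C)CC=O | intermediate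
4 | ethyl (6R)-4-hydroxy-6-methyl-2-oxocyclohexane-1-carboxylate (aldol adduct, C1/C4 epimers) | CCOC(=O)C1C(=O)CC(O)C[C@H]1C | intermediate
5 | ethyl (1S,6R)-6-methyl-2-oxocyclohex-3-ene-1-carboxylate | CCOC(=O)[C@@H]1C(=O)C=CC[C@H]1C | intermediate
6 | ethyl (1R,6R)-1,6-dimethyl-2-oxocyclohex-3-ene-1-carboxylate | CCOC(=O)[C@@]1(C)C(=O)C=CC[C@H]1C | intermediate
7 | lithium (5R,6R)-6-(ethoxycarbonyl)-5,6-dimethylcyclohex-1-en-1-olate | CCOC(=O)[C@@]1(C)C([O-])=CCC[C@H]1C.[Li+] | intermediate
8 | ethyl (1R,6R)-1,6-dimethyl-2-{[(trifluoromethyl)sulfonyl]oxy}cyclohex-2-ene-1-carboxylate | CCOC(=O)[C@@]1(C)C(OS(=O)(=O)C(F)(F)F)=CCC[C@H]1C | intermediate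
9 | ethyl (1R,6R)-1,2,6-trimethylcyclohex-2-ene-1-carboxylate | CCOC(=O)[C@@]1(C)C(C)=CCC[C@H]1C | intermediate
10 | [(1R,6R)-1,2,6-trimethylcyclohex-2-en-1-yl]methanol | OC[C@@]1(C)C(C)=CCC[C@H]1C | intermediate
11 | (1R,6R)-1,2,6-trimethylcyclohex-2-ene-1-carbaldehyde | O=C[C@@]1(C)C(C)=CCC[C@H]1C | intermediate
12 | (5R,6R)-6-ethenyl-1,5,6-trimethylcyclohex-1-ene | C=C[C@@]1(C)C(C)=CCC[C@H]1C | intermediate
13 | 1-bromobut-2-yne | CC#CCBr | starting material
14 | sodium lithium 1,3-dianion of ethyl acetoacetate | [Li+].[Na+].[CH2-]C(=O)[CH-]C(=O)OCC | intermediate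
15 | ethyl 3-oxooct-6-ynoate | CC#CCCC(=O)CC(=O)OCC | intermediate
16 | sodium (2Z)-1-ethoxy-1-oxooct-2-en-6-yn-3-olate | [Na+].CC#CCC/C([O-])=C/C(=O)OCC | intermediate
17 | ethyl (2Z)-3-[(diethoxyphosphoryl)oxy]oct-2-en-6-ynoate | CC#CCC/C(OP(=O)(OCC)OCC)=C/C(=O)OCC | intermediate
18 | ethyl (2E)-3-methyloct-2-en-6-ynoate | CC#CCC/C(C)=C/C(=O)OCC | intermediate
19 | (2E)-3-methyloct-2-en-6-yn-1-ol | CC#CCC/C(C)=C/CO | intermediate
20 | (2E,6E)-7-[chlorobis(cyclopentadienyl)zirconio]-3-methylocta-2,6-dien-1-ol as its O-ZrCp2Cl alkoxide | C/C(=C\CC/C(C)=C/CO[Zr](Cl)(C1C=CC=C1)C1C=CC=C1)[Zr](Cl)(C1C=CC=C1)C1C=CC=C1 | intermediate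
21 | (2E,6E)-7-iodo-3-methylocta-2,6-dien-1-ol | C/C(I)=C\CC/C(C)=C/CO | intermediate
22 | (2E,6E)-1-bromo-7-iodo-3-methylocta-2,6-diene | C/C(I)=C\CC/C(C)=C/CBr | intermediate
23 | 2-methylprop-2-en-1-ol (methallyl alcohol) | CC(=C)CO | starting material
24 | dilithium 2-(oxidomethyl)prop-2-en-1-ide | [Li+].[Li+].[CH2-]C(=C)C[O-] | intermediate
25 | (5E,9E)-10-iodo-6-methyl-2-methylideneundeca-5,9-dien-1-ol | C/C(I)=C\CC/C(C)=C/CCC(=C)CO | intermediate
26 | 9-{2-[(1R,6R)-1,2,6-trimethylcyclohex-2-en-1-yl]ethyl}-9-borabicyclo[3.3.1]nonane | C(C[C@@]1(C)C(C)=CCC[C@H]1C)B1C2CCCC1CCC2 | intermediate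
27 | (5E,9E)-6,10-dimethyl-2-methylidene-12-[(1R,6R)-1,2,6-trimethylcyclohex-2-en-1-yl]dodeca-5,9-dien-1-ol | CC1=CCC[C@@H](C)[C@@]1(C)CC/C(C)=C/CC/C(C)=C/CCC(=C)CO | intermediate
28 | (5E,9E)-6,10-dimethyl-2-methylidene-12-[(1R,6R)-1,2,6-trimethylcyclohex-2-en-1-yl]dodeca-5,9-dien-1-yl prop-2-enoate | CC1=CCC[C@@H](C)[C@@]1(C)CC/C(C)=C/CC/C(C)=C/CCC(=C)COC(=O)C=C | intermediate
29 | 4-{(3E,7E)-4,8-dimethyl-10-[(1R,6R)-1,2,6-trimethylcyclohex-2-en-1-yl]deca-3,7-dien-1-yl}furan-2(5H)-one | CC1=CCC[C@@H](C)[C@@]1(C)CC/C(C)=C/CC/C(C)=C/CCC1=CC(=O)OC1 | target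

**Step count**
Total: 17 steps. Longest linear sequence: 10 steps (steps 1–7, then 15–17; the chain branch 8–14, then 15–17, is equally long).

**Three steps most likely to fail**

Step 14 (dianion alkylation in the presence of the vinyl iodide; lithium–iodine exchange or elimination could compete). Fallback: set out from 21 and borane 26 and run the Suzuki coupling first, under the step 15 conditions, to give (2E,6E)-3,7-dimethyl-9-[(1R,6R)-1,2,6-trimethylcyclohex-2-en-1-yl]nona-2,6-dien-1-ol F2. Convert it with CBr4/PPh3 to (5R,6R)-6-[(3E,7E)-9-bromo-3,7-dimethylnona-3,7-dien-1-yl]-1,5,6-trimethylcyclohex-1-ene F3, and only then alkylate dianion 24, now with no vinyl iodide in the molecule. This comes back to the route at 27, at the price of a longer linear sequence (12 steps).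

Step 3 (competing 1,2-reduction, or sluggish triflation of the borane-complexed enolate). Fallback: set out from 6 and hydrogenate the enone (H2, Pd/C, EtOAc) to ethyl (1R,2R)-1,2-dimethyl-6-oxocyclohexane-1-carboxylate F1. This ketone can enolise only toward its CH2 side, so KN(SiMe3)2 then PhNTf2 in THF at −78 °C gives the same enol triflate, coming back to the route at 8.

Step 15 (slow transmetalation of the β-quaternary alkylborane with the hindered trisubstituted vinyl iodide). Fallback: switch to a Negishi coupling. Set out from 12: hydroboration with 9-BBN and oxidative work-up (NaOH, H2O2) gives 2-[(1R,6R)-1,2,6-trimethylcyclohex-2-en-1-yl]ethan-1-ol F4. PPh3, I2 and imidazole give (5R,6R)-6-(2-iodoethyl)-1,5,6-trimethylcyclohex-1-ene F5. Zinc dust with LiCl in THF gives iodo{2-[(1R,6R)-1,2,6-trimethylcyclohex-2-en-1-yl]ethyl}zinc F6, which is coupled with vinyl iodide 25 using Pd(OAc)2/SPhos (tolerant of the free hydroxyl). This comes back to the route at 27.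

**Further compounds**
F1 | step 3 | ethyl (1R,2R)-1,2-dimethyl-6-oxocyclohexane-1-carboxylate | CCOC(=O)[C@@]1(C)C(=O)CCC[C@H]1C
F2 | step 14 | (2E,6E)-3,7-dimethyl-9-[(1R,6R)-1,2,6-trimethylcyclohex-2-en-1-yl]nona-2,6-dien-1-ol | CC1=CCC[C@@H](C)[C@@]1(C)CC/C(C)=C/CC/C(C)=C/CO
F3 | step 14 | (5R,6R)-6-[(3E,7E)-9-bromo-3,7-dimethylnona-3,7-dien-1-yl]-1,5,6-trimethylcyclohex-1-ene | CC1=CCC[C@@H](C)[C@@]1(C)CC/C(C)=C/CC/C(C)=C/CBr
F4 | step 15 | 2-[(1R,6R)-1,2,6-trimethylcyclohex-2-en-1-yl]ethan-1-ol | CC1=CCC[C@@H](C)[C@@]1(C)CCO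
F5 | step 15 | (5R,6R)-6-(2-iodoethyl)-1,5,6-trimethylcyclohex-1-ene | CC1=CCC[C@@H](C)[C@@]1(C)CCI
F6 | step 15 | iodo{2-[(1R,6R)-1,2,6-trimethylcyclohex-2-en-1-yl]ethyl}zinc | CC1=CCC[C@@H](C)[C@@]1(C)CC[Zn]I
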